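The earlier runs and the new flask are simulated from invented constants; the scatter is artificial.

| flask | Sbt | Sbt2 | Rea | Ctl | remark | time |
|---|---|---|---|---|---|---|
| oak | 0.20 M | 0.20 M | 4 equiv | 5 mol% | run made earlier |  |
| flask | 0.20 M | 0.20 M | 2.00 equiv | 5 mol% |  | 15 h |
oak run (percent of the Sbt and Sbt2 together charged)

| time / h | Sbt / % | Sbt2 / % | Tgt2 / % |
|---|---|---|---|
| 0.250 | 46.5 | 48.8 | 5.5 |
| 0.417 | 45.5 | 48.1 | 4.5 |
| 0.667 | 42.0 | 47.4 | 5.8 |
| 1.00 | 44.0 | 46.3 | 9.2 |
| 2.00 | 37.1 | 44.3 | 12.7 |
| 3.00 | 37.4 | 42.4 | 16.1 |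

(each reading ± 1 percentage point)
- Ctl is single-handed; Sbt and Sbt2 are mirror images of each other, charged as a racemate, each of them at the stated concentration
- reactions considered so far: Rea + Ctl -> Rea.Ctl; 2 Rea -> Tgt; Sbt <-> Sbt2; Rea + Ctl + Sbt -> Ctl + Tgt2; Rea + Ctl + Sbt2 -> Ctl + Tgt3
- an excess is the difference of the two amounts in percent of their sum
- an excess is below zero if the other one leads
1. part of the Sbt and Sbt2 charged together that has reacted at 15 h
2. excess of Tgt2 over Tgt3 in the product at 15 h
3. excess of Sbt2 over Sbt among what is left of the two at 15 h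

- In a one-step world, with Ctl intact and rate proportional to c_Rea, the log-loss L (minus the logarithm of the fraction of Sbt and Sbt2 left, the pseudo-first-order exponent) grows with the dose, the time integral of c_Rea.
- Our bound from above, as good as one scattered reading allows: if c_Rea stayed at its charge and the rate read from the earliest oak reading, halved for the flask's Rea, ran the whole 15 h, L would reach 1.44 and c 76.4 %.
- Our bound from below: if the flask made half of the oak L of 0.226 read at 3.00 h and then stopped, c would be 10.7 %.
- To tighten this, we take the oak L of 0.102 read at 1.00 h: as read, the mean rate of L falls 1.65-fold after that reading.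
- If 2 Rea -> Tgt does the fading, the reciprocal of c_Rea climbs linearly, relative to charge, with slope b, read here as 0.554 /h in oak and proportional to the Rea charge.
- Replacing the curve by its mean, the charge cancels and the dose follows the logarithm of one plus bt. We carry the dose ratio D, the flask's 15 h over oak's 3.00 h, 1.67, which gives c 31.5 %.
- The forecast gives c 31 % (23 % to 40 %), eP 49 % (38 % to 60 %) and eS 2 % (0.5 % to 7 %), saying “Racemisation keeps running as Rea dies”; its c lies inside our bracket .
- The flask gives c 27.8 %, eP 44.0 % and eS 3.25 %, with c inside the bracket .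

    Rea + Ctl → Rea.Ctl (k = 9.40 × 10⁻⁵ /M/s)
    2 Rea → Tgt (k = 9.80 × 10⁻⁵ /M/s)
    Sbt ⇌ Sbt2 (k = 2.40 × 10⁻⁵ /s)
    Rea + Ctl + Sbt → Ctl + Tgt2 (k = 0.00980 /M²/s)
    Rea + Ctl + Sbt2 → Ctl + Tgt3 (k = 0.00350 /M²/s)

- At 15.0 h, Rea.Ctl holds 47.1 % of the catalyst charged in the flask. The flask's L is 1.44 times the oak L as read at 3.00 h, less than D. On the neighbour flask with 8.5 mol% of Ctl, D scaled by the Ctl charges gives c 47.4 %, and that flask stands at 39.3 %.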